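The numbers in the tables were computed with constants of no real substance; scatter was added.

6 questions stand on 5 flasks that differ in how the starting material and the coupling partner go in and, for Friday's, in the temperature of the addition.

| setting | south-west | north | Friday's | Saturday's | Thursday's | Tuesday's | Sunday's |
|---|---|---|---|---|---|---|---|
| starting material | 0.19 M | 0.095 M | 0.19 M (fed, over 50 h) | 0.19 M | 0.19 M | 0.19 M (fed, over 50 h) | 0.19 M |
| coupling partner | 0.38 M | 0.38 M | 0.380 M | 0.380 M (fed, over 50 h) | 0.380 M (fed, over 5.0 h) | 0.380 M | 0.380 M (in portions, 5, over 50 h) |
| temperature | −20 °C | −20 °C |  | −20 °C | −20 °C | −20 °C | −20 °C |
| remark | run made earlier | run made earlier | the addition at −40 °C, then warmed to −20 °C; the feed brings no volume worth counting | all else is in the flask from the start; the feed brings no volume worth counting | all else is in the flask from the start; the feed brings no volume worth counting | all else is in the flask from the start; the feed brings no volume worth counting | first portion at the start, last at 50 h |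
| time |  |  | 2.5 d | 2.5 d | 2.5 d | 2.5 d | 2.5 d |

south-west run (percent of the starting material charged)

| time / d | target / % | starting material / % |
|---|---|---|
| 0.208 | 29 | 37 |
| 0.333 | 36 | 24 |
| 0.500 | 42 | 11 |
| 0.625 | 46 | 3 |
| 1.04 | 45 | 2 |
| 1.67 | 47 | 1 |
| 2.50 | 47 | 1 |

north run (percent of the starting material charged)

| time / h | target / % | starting material / % |
|---|---|---|
| 1.33 | 12 | 75 |
| 2.00 | 18 | 65 |
| 3.00 | 22 | 55 |
| 5.00 | 28 | 41 |
| 8.00 | 40 | 25 |
| 12.0 | 43 | 11 |
| 20.0 | 48 | 5 |

(standard deviation of a reading: 1.5 percentage points)

- percentages count the starting material that a species holds: one idle adduct or side product B counts as two
- target is meant together with its idle adduct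
- what was read earlier has a scatter of 1.5 percentage points, one standard deviation
- reactions considered so far: starting material + coupling partner -> target; starting material -> side product A; starting material + target <-> idle adduct; starting material + target -> side product B
- the earlier runs do not show what temperature does; that part of a forecast is a guess
- in an amount of target, one idle adduct counts as one target

- the best flask by amount of target, in percent of the starting material charged; "all alike" if 1.5 percentage points covers them all (Friday's / Saturday's / Thursday's / Tuesday's / Sunday's / all alike)
- amount of target at the end, in percent of the starting material charged, Friday's
- amount of target at the end, in percent of the starting material charged, Saturday's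
- amount of target at the end, in percent of the starting material charged, Thursday's
- amount of target at the end, in percent of the starting material charged, Tuesday's
- amount of target at the end, in percent of the starting material charged, Sunday's

In the south-west run, target ends at f = 47.5% of the starting material consumed, while the partner averages b = 0.335 M between its start and its end. Coupling is pseudo-first-order in starting material, so the target share is b/(b + c*). That gives c* = 0.371 M, the balance concentration, the partner level at which coupling and the loss to side product A take equal shares. In the north run, the same c* gives 49.1% against a reading of 50.5%, although that run holds less starting material.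

Two extreme flasks can be reckoned in the head. With the full partner charge present throughout, the share at −20 °C is 50.6%, and Tuesday's should lie near this ceiling. At the other extreme, the partner trickles in. Starting material in the north run has a life τ = 5.56 h, and Saturday's feed lasts longer than that. One life delivers 0.0422 M of partner, which gives a share of 10.2%. Starved starting material lives longer than τ, so Saturday's should lie somewhat above this floor. Sunday's first portion, 0.0760 M, gives 17.0%. Thursday's feed lasts about one life, so it falls between the extremes.

The forecast commits to 51% for Friday's, 14% for Saturday's, 39% for Thursday's, 49% for Tuesday's and 18% for Sunday's, with Friday's best: “Starving the partner is costly, because side product A wins early.” Its Saturday's figure stands above the floor reckoned here.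

The flasks give 47.7% for Friday's, 15.2% for Saturday's, 39.8% for Thursday's, 45.2% for Tuesday's and 19.5% for Sunday's, so Friday's is best.

    starting material + coupling partner → target (k = 0.276 M⁻¹ h⁻¹, Ea = 47.0 kJ mol⁻¹)
    starting material → side product A (k = 0.0838 h⁻¹, Ea = 90.0 kJ mol⁻¹)
    starting material + target ⇌ idle adduct, settled at all times (K = 4.49 M⁻¹, ΔH = −43.0 kJ mol⁻¹)
    starting material + target → side product B (k = 0.146 M⁻¹ h⁻¹, Ea = 67.0 kJ mol⁻¹)
    (constants at −20 °C)

The step to side product A has the largest single effect on the gap between Friday's and Saturday's: removing it turns 32 percentage points into −8.1 points. Through c*, Saturday's 15.2% of target against 82.9% of side product A means the starting material met about 0.0682 M of partner, less than the 0.169 M mean over the feed. Scaling that level to 0.23 M of partner, in a flask otherwise like Saturday's, gives 10.0%; that flask holds 10.5%.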